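**Retrosynthetic overview**

1. Labels: quinolone A carries the 2,2-dimethyl-dihydropyran ring A; quinolone B carries dihydropyran ring B. Rings A and B share the bond C-a–C-b (C-a = CH bonded to CMe2; C-b = CH bonded to the ring-B oxygen and to C3 of quinolone A); C-c = ring-B CH bearing CH2CMe2OH.
2. Enabling feature: in ring A, C-b is at the aldehyde oxidation level (one O plus the nucleophilic C3 of quinolone A) and the O–CMe2 carbon is at the acetone oxidation level. Ring A is therefore a cationic 2-oxadiene (C3=C4–O+=CMe2 of quinolone A) added across an enol ether C-a=C-b that is the C2=C3 bond of a 4H-pyran ring B.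
3. Disconnections: (i) O–Si cleavage last; (ii) ring A by an acid-triggered formal [4+2] (oxa-Povarov type) that makes C3(quinolone A)–C-b and C-a–CMe2 from isopropenyl ether 11 and the chiral 4H-pyranoquinolinone 9; (iii) ring B by organocatalytic Michael addition/lactolisation of 4-hydroxy-1-methylquinolin-2-one to an enal, then dehydration.
4. Ring order: ring B (step 3, sets C-c by catalyst control), enol ether (step 4), ring A (step 7, sets C-a and C-b from C-c).

Key step: step 7

Remark: the side-chain tertiary alcohol is carried as its tert-butyldimethylsilyl ether from step 1 to step 8, because a free hydroxyl would trap the oxocarbenium ions of steps 4 and 7 as bridged acetals; compounds 1, 3 and 5 are taken as commercial.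

**Route**

Step 1
Reactants: 1 2-methylpent-4-en-2-ol
Product: 2 tert-butyldimethyl[(2-methylpent-4-en-2-yl)oxy]silane
Conditions: TBSOTf, 2,6-lutidine, CH2Cl2, 0 °C to rt
Reagents that add atoms: tert-butyldimethylsilyl triflate, CC(C)(C)[Si](C)(C)OS(=O)(=O)C(F)(F)F
Why: Silylation of a hindered tertiary alcohol with a silyl triflate and 2,6-lutidine is standard protection chemistry and gives an ether that should survive the amine, base and catalytic-acid steps that follow.

Step 2
Reactants: 2 tert-butyldimethyl[(2-methylpent-4-en-2-yl)oxy]silane; 3 (E)-but-2-enal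
Product: 4 (E)-5-[(tert-butyldimethylsilyl)oxy]-5-methylhex-2-enal
Conditions: 3 (5 equiv), second-generation Hoveyda–Grubbs catalyst RuCl2(H2IMes)(=CH-C6H4-2-OiPr) (3 mol %), CH2Cl2, 40 °C
Reagents that add atoms: none
Why: Olefin cross-metathesis of a terminal alkene with excess crotonaldehyde is a reliable route to enals, and the conjugated double bond should form with E geometry under thermodynamic control.

Step 3
Reactants: 4 (E)-5-[(tert-butyldimethylsilyl)oxy]-5-methylhex-2-enal; 5 4-hydroxy-1-methylquinolin-2(1H)-one
Product: 7 (4R)-4-{2-[(tert-butyldimethylsilyl)oxy]-2-methylpropyl}-2-hydroxy-6-methyl-3,4-dihydro-2H-pyrano[3,2-c]quinolin-5(6H)-one (anomer mixture), via open-chain Michael aldehyde 6 (not isolated)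
Conditions: (S)-2-[diphenyl(trimethylsilyloxy)methyl]pyrrolidine (20 mol %), PhCO2H (20 mol %), CH2Cl2, rt
Reagents that add atoms: none
Why: Iminium-ion catalysis with a diarylprolinol silyl ether (Jørgensen–Hayashi type Michael addition) is precedented for 4-hydroxycoumarins and related enolised cyclic 1,3-dicarbonyl compounds with enals; C3 of 5 should add to the β-carbon of the (E)-iminium ion on the face opposite to the CPh2(OSiMe3) group of the (S)-catalyst, which sets C-c as R, and the 4-hydroxyl then closes ring B as the lactol.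

Step 4
Reactants: 7 the (4R)-lactol
Product: 9 (R)-4-{2-[(tert-butyldimethylsilyl)oxy]-2-methylpropyl}-6-methyl-4H-pyrano[3,2-c]quinolin-5(6H)-one, via anomeric mesylate 8 (not isolated)
Conditions: MsCl, Et3N, CH2Cl2, 0 °C to rt
Reagents that add atoms: none
Why: Sulfonylation of a 2-deoxy-type lactol followed by base-induced elimination is the standard lactol-to-glycal dehydration; it can only give the C2=C3 enol ether because C3 carries the only β-hydrogens, and it leaves the C4 stereocentre untouched.

Step 5
Reactants: 5 4-hydroxy-1-methylquinolin-2(1H)-one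
Product: 10 1-methyl-2-oxo-1,2-dihydroquinolin-4-yl acetate
Conditions: Ac2O, pyridine, 4-(dimethylamino)pyridine (5 mol %), CH2Cl2, 0 °C to rt
Reagents that add atoms: acetic anhydride, CC(=O)OC(C)=O
Why: O-Acylation of the acidic 4-hydroxyl is routine and fixes the future enol-ether carbon on oxygen and not on C3.

Step 6
Reactants: 10 1-methyl-2-oxo-1,2-dihydroquinolin-4-yl acetate
Product: 11 1-methyl-4-(prop-1-en-2-yloxy)quinolin-2(1H)-one
Conditions: Cp2TiMe2 (2.5 equiv), toluene, 65 °C, dark; filtration through basic alumina
Reagents that add atoms: dimethyltitanocene, [CH3-].[CH3-].[CH-]1C=CC=C1.[CH-]1C=CC=C1.[Ti+4]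
Why: Petasis methylenation converts aryl and enol esters into isopropenyl ethers through Cp2Ti=CH2 and an oxatitanacyclobutane under neutral conditions, and the much less electrophilic pyridone-type lactam carbonyl should not react.

Step 7
Reactants: 9 (R)-4-{2-[(tert-butyldimethylsilyl)oxy]-2-methylpropyl}-6-methyl-4H-pyrano[3,2-c]quinolin-5(6H)-one; 11 1-methyl-4-(prop-1-en-2-yloxy)quinolin-2(1H)-one
Product: 14 tert-butyldimethylsilyl ether of the target (C-a R; C-b S; C-c R; rings A and B cis-fused), via aryl oxocarbenium ion 12 (not isolated), via ring-B oxocarbenium ion 13 (not isolated)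
Conditions: HNTf2 (10 mol %), 4 Å molecular sieves, CH2Cl2, −78 to −40 °C, 11 (2.5 equiv) added by syringe pump to 9; Et3N quench
Reagents that add atoms: none
Why: Proposed new method: HNTf2 should protonate the unhindered CH2 of the 1,1-disubstituted enol ether 11 to give the cationic 2-oxadiene 12 (C3=C4–O+=CMe2 of quinolone A); its CMe2 carbon is attacked by the nucleophilic C3 of enol ether 9, and the ring-B oxocarbenium ion 13 so formed is captured at C2 by C3 of quinolone A, loss of H+ regenerating the acid. The closest known reaction type is the oxa-Povarov reaction (formal inverse-electron-demand [4+2] of aryl oxocarbenium ions with alkenes to give chromans) and its nitrogen parent, the Povarov reaction of N-aryl iminium ions with cyclic enol ethers; new here are the ketone-derived cation, the 4-oxy-2-quinolone as the aryl part and an enol ether as the 2π partner. Ring A closes as a stepwise formal [4+2], its second bond by a 6-(enolendo)-exo-trig Friedel–Crafts attack on the oxocarbenium carbon. C-a is set by attack of 12 on the face of the C2=C3 bond anti to the C4 side chain, which allylic strain against the C5 carbonyl holds pseudoaxial; C-b is then set cis to it because the O-tethered quinolone, now pseudoaxial on C-a, can reach the neighbouring cationic carbon only from its own face, and a trans fusion would force both ring-B substituents into the disfavoured pseudoequatorial positions. The step needs cross-coupling instead of self-coupling of 11 and protonation of 11 instead of 9: the α-methyl group makes 11 the faster protonated enol ether whereas the β-substituted, ring-fused 9 is protonated slowly, and syringe-pump addition keeps the concentration of 11 too low to intercept its own cation.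

Step 8
Reactants: 14 tert-butyldimethylsilyl ether of the target
Product: 15 CNP0202276.1
Conditions: Bu4NF, THF, 50 °C; water work-up
Reagents that add atoms: none
Why: Fluoride-mediated cleavage of the silyl ether is standard, and basic fluoride is chosen over acid because the doubly activated C-b–O bond of the target could ionise under acid and be recaptured by the freed tertiary hydroxyl.

**Compound list**

1 | 2-methylpent-4-en-2-ol | C=CCC(C)(C)O | starting material
2 | tert-butyldimethyl[(2-methylpent-4-en-2-yl)oxy]silane | C=CCC(C)(C)O[Si](C)(C)C(C)(C)C | intermediate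
3 | (E)-but-2-enal (crotonaldehyde) | C/C=C/C=O | starting material
4 | (E)-5-[(tert-butyldimethylsilyl)oxy]-5-methylhex-2-enal | O=C/C=C/CC(C)(C)O[Si](C)(C)C(C)(C)C | intermediate
5 | 4-hydroxy-1-methylquinolin-2(1H)-one | Cn1c(=O)cc(O)c2ccccc12 | starting material
6 | (R)-5-[(tert-butyldimethylsilyl)oxy]-3-(4-hydroxy-1-methyl-2-oxo-1,2-dihydroquinolin-3-yl)-5-methylhexanal (open-chain Michael adduct) | Cn1c(=O)c(c(O)c2ccccc12)[C@@H](CC=O)CC(C)(C)O[Si](C)(C)C(C)(C)C | intermediate
7 | (4R)-4-{2-[(tert-butyldimethylsilyl)oxy]-2-methylpropyl}-2-hydroxy-6-methyl-3,4-dihydro-2H-pyrano[3,2-c]quinolin-5(6H)-one, mixture of C2 anomers | OC1Oc2c(c(=O)n(C)c3ccccc23)[C@@H](C1)CC(C)(C)O[Si](C)(C)C(C)(C)C | intermediate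
8 | anomeric methanesulfonate of 7 (C2-OMs, anomer mixture) | CS(=O)(=O)OC1Oc2c(c(=O)n(C)c3ccccc23)[C@@H](C1)CC(C)(C)O[Si](C)(C)C(C)(C)C | intermediate
9 | (R)-4-{2-[(tert-butyldimethylsilyl)oxy]-2-methylpropyl}-6-methyl-4H-pyrano[3,2-c]quinolin-5(6H)-one | C1=COc2c(c(=O)n(C)c3ccccc23)[C@@H]1CC(C)(C)O[Si](C)(C)C(C)(C)C | intermediate
10 | 1-methyl-2-oxo-1,2-dihydroquinolin-4-yl acetate | CC(=O)Oc1cc(=O)n(C)c2ccccc12 | intermediate
11 | 1-methyl-4-(prop-1-en-2-yloxy)quinolin-2(1H)-one | C=C(C)Oc1cc(=O)n(C)c2ccccc12 | intermediate
12 | (1-methyl-2-oxo-1,2-dihydroquinolin-4-yl)(propan-2-ylidene)oxonium bistriflimide (cationic 2-oxadiene) | CC(C)=[O+]c1cc(=O)n(C)c2ccccc12.[N-](S(=O)(=O)C(F)(F)F)S(=O)(=O)C(F)(F)F | intermediate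
13 | ring-B oxocarbenium bistriflimide: 9 alkylated at C3 (anti to the C4 side chain) by the CMe2–O–quinolone A unit, with C2=O+ | Cn1c(=O)cc(c2ccccc12)OC(C)(C)[C@H]1C=[O+]c2c(c(=O)n(C)c3ccccc23)[C@@H]1CC(C)(C)O[Si](C)(C)C(C)(C)C.[N-](S(=O)(=O)C(F)(F)F)S(=O)(=O)C(F)(F)F | intermediate
14 | tert-butyldimethylsilyl ether of the target: as 15 with the side-chain tertiary OH as OSiMe2tBu; C-a R, C-b S, C-c R | Cn1c(=O)c2c(c3ccccc31)OC(C)(C)[C@H]1[C@@H]2Oc2c(c(=O)n(C)c3ccccc23)[C@@H]1CC(C)(C)O[Si](C)(C)C(C)(C)C | intermediate
15 | CNP0202276.1: two 1-methylquinolin-2-ones, quinolone A fused at C3/C4-O to the 2,2-dimethyl-dihydropyran ring A, whose CH–CH bond (C-a R, C-b S, hydrogens cis) is shared with dihydropyran ring B of quinolone B; C-b bonded to the ring-B oxygen; C-c (R) bears CH2C(CH3)2OH trans to the CMe2 carbon | Cn1c(=O)c2c(c3ccccc31)OC(C)(C)[C@H]1[C@@H]2Oc2c(c(=O)n(C)c3ccccc23)[C@@H]1CC(C)(C)O | target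

**Step count and risks**

Total step count: 8. Longest linear sequence: 6 steps (steps 1, 2, 3, 4, 7, 8); steps 5 and 6 form the second branch.

Steps most likely to fail:

Step 7 (proposed new method). The isopropenyl ether may couple with its own cation, 9 may be protonated competitively, or the acid may strip the silyl ether. Fallback from 9 back to 14, in which the cation and the nucleophile are brought in separately by known reaction types. 2,2-Dimethoxypropane with catalytic BF3·OEt2 (CH2Cl2, −78 °C) should add to the enol ether of 9 in an acetal–enol ether condensation, anti to the C4 side chain, to give the 2-methoxy-3-(2-methoxypropan-2-yl) acetal F1. F1 and 5 with BF3·OEt2 in MeCN at 0 °C should give, by Friedel–Crafts type C-alkylation of C3 of 5 at the anomeric carbon, the C-aryl pyran F2. On warming, the tertiary methyl ether should ionise and the 4-hydroxyl of quinolone A should close ring A with loss of methanol. Reversible opening of ring B at the doubly activated C-b should let the cis-fused isomer accumulate, which gives 14.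

Step 6. Acyl transfer from the vinylogous anhydride to the titanium reagent, or methylenation at the lactam carbonyl, may erode the yield. Fallback from 5 back to 11 without a carbonyl olefination. Mitsunobu O-alkylation of 5 with 1-bromopropan-2-ol (PPh3, DIAD, THF) should give racemic 4-[(1-bromopropan-2-yl)oxy]-1-methylquinolin-2(1H)-one F3. E2 dehydrobromination (KOtBu, THF, 0 °C) should then give 11, because the only β-hydrogen sits on the oxygen-bearing carbon.

Step 3. Conjugate addition next to the neopentyl-type chain may be slow, γ-deprotonation to a dienamine may compete, and facial selectivity may erode. Fallback from 4 back to 7, setting C-c by transition-metal catalysis instead: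
- Luche reduction of 4 (NaBH4, CeCl3·7H2O, MeOH) should give the allylic alcohol F4.
- ClCO2Me/pyridine should give the methyl carbonate F5.
- Iridium-catalysed branched-selective asymmetric allylic alkylation of 5 at C3 ([Ir(cod)Cl]2, Feringa-type phosphoramidite ligand of the antipode that gives the drawn configuration, DBU, THF) should give the branched alkene F6.
- Hydroboration/oxidation (9-BBN, THF; then NaBO3) should give the primary alcohol F7.
- Oxidation (TEMPO cat., PhI(OAc)2, CH2Cl2) should give aldehyde 6, which closes to lactol 7.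

Further compounds
F1 | step 7 | (3S,4R)-4-{2-[(tert-butyldimethylsilyl)oxy]-2-methylpropyl}-2-methoxy-3-(2-methoxypropan-2-yl)-6-methyl-3,4-dihydro-2H-pyrano[3,2-c]quinolin-5(6H)-one, anomer mixture | COC(C)(C)[C@H]1C(OC)Oc2c(c(=O)n(C)c3ccccc23)[C@@H]1CC(C)(C)O[Si](C)(C)C(C)(C)C
F2 | step 7 | (2S,3R,4R)-4-{2-[(tert-butyldimethylsilyl)oxy]-2-methylpropyl}-2-(4-hydroxy-1-methyl-2-oxo-1,2-dihydroquinolin-3-yl)-3-(2-methoxypropan-2-yl)-6-methyl-3,4-dihydro-2H-pyrano[3,2-c]quinolin-5(6H)-one | COC(C)(C)[C@H]1[C@@H](c2c(O)c3ccccc3n(C)c2=O)Oc2c(c(=O)n(C)c3ccccc23)[C@@H]1CC(C)(C)O[Si](C)(C)C(C)(C)C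
F3 | step 6 | 4-[(1-bromopropan-2-yl)oxy]-1-methylquinolin-2(1H)-one, racemic | CC(CBr)Oc1cc(=O)n(C)c2ccccc12
F4 | step 3 | (E)-5-[(tert-butyldimethylsilyl)oxy]-5-methylhex-2-en-1-ol | OC/C=C/CC(C)(C)O[Si](C)(C)C(C)(C)C
F5 | step 3 | methyl (E)-5-[(tert-butyldimethylsilyl)oxy]-5-methylhex-2-en-1-yl carbonate | COC(=O)OC/C=C/CC(C)(C)O[Si](C)(C)C(C)(C)C
F6 | step 3 | (R)-3-{5-[(tert-butyldimethylsilyl)oxy]-5-methylhex-1-en-3-yl}-4-hydroxy-1-methylquinolin-2(1H)-one | Cn1c(=O)c(c(O)c2ccccc12)[C@@H](C=C)CC(C)(C)O[Si](C)(C)C(C)(C)C
F7 | step 3 | (S)-3-{5-[(tert-butyldimethylsilyl)oxy]-1-hydroxy-5-methylhexan-3-yl}-4-hydroxy-1-methylquinolin-2(1H)-one | Cn1c(=O)c(c(O)c2ccccc12)[C@@H](CCO)CC(C)(C)O[Si](C)(C)C(C)(C)C
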